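Ring labels: the upper isoflavan is rings A (benzo), C (pyran) and B (3-aryl). The lower isoflavan is rings D (benzo), F (pyran) and E (3-aryl, also bonded to upper C4).
Cuts: four benzyl ethers and one temporary C2 alkoxy group on each pyran come off first. Ring F is then cut at C3–C4 and O1–C2 in one retro oxa-[4+2], ring C is cut the same way together with its C4–ring E bond, and the aryl–vinyl bonds of rings B and E fall to Suzuki couplings.
Enabling feature: in each chroman, O1–C8a–C4a–C4 is an o-hydroxybenzyl unit whose C4 lies ortho to O1 and para to the 7-oxygen, which makes it a latent o-quinone methide. C2–C3 with its 2,4-dioxygenated aryl ring is a latent (E)-β-alkoxystyrene, and the alkoxy helper reverses the styrene polarity so that the aryl group ends on C3 (isoflavan) rather than C2 (flavan).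
Forward order: rings A, B, D and E are bought as arenes. Ring C forms first from the ring E Grignard, the ring A aldehyde and the ring B enol ether. The ring E bromide then becomes a second enol ether, and ring F closes last on the parent o-quinone methide of ring D.
Stereochemistry: both C3 centres come from face shielding by one auxiliary, (1S,2R)-2-phenylcyclohexanol, on (E)-enol ethers. Upper C4 comes from the endo approach to an (E)-o-quinone methide (3,4-trans). Both C2 acetal centres are erased together with the auxiliaries in one ionic reduction.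

Key step: step 10

Assumption: the sense of induction of the (1S,2R)-2-phenylcyclohexyl group is taken from the s-trans, phenyl-shielded conformer of the enol ether (attack on the Re face of the oxygen-bearing alkene carbon); if the opposite sense were found, the equally available (1R,2S) alcohol would be used throughout.

Step 1
Reactants: 1 2-bromo-5-methoxyphenol
Product: 2 2-(benzyloxy)-1-bromo-4-methoxybenzene
Conditions: BnBr, K2CO3, DMF, rt
Reagents that add atoms: benzyl bromide, BrCc1ccccc1
Why: Williamson ether synthesis on the only acidic OH gives a benzyl ether that tolerates the magnesium, palladium and silyl triflate steps and leaves by hydrogenolysis at the end.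

Step 2
Reactants: 3 (1S,2R)-trans-2-phenylcyclohexanol
Product: 6 (1S,2R)-1-(ethynyloxy)-2-phenylcyclohexane, via dichlorovinyl ether 4 (not isolated), via lithium alkoxyacetylide 5 (not isolated)
Conditions: KH, THF, 0 °C; Cl2C=CHCl, −50 °C to rt; n-BuLi (2.4 equiv), −78 to −40 °C; H2O
Reagents that add atoms: trichloroethylene, ClC=C(Cl)Cl
Why: In the standard ynol ether synthesis from trichloroethylene the alkoxide adds to dichloroacetylene formed in the flask, n-BuLi then effects β-elimination and chlorine–lithium exchange, and protonation gives the terminal alkynyl ether without touching the two stereocentres of the auxiliary.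

Step 3
Reactants: 6 (1S,2R)-1-(ethynyloxy)-2-phenylcyclohexane
Product: 7 2-[(E)-2-{[(1S,2R)-2-phenylcyclohexyl]oxy}ethenyl]-4,4,5,5-tetramethyl-1,3,2-dioxaborolane
Conditions: HBpin, Cp2Zr(H)Cl (5 mol %), CH2Cl2, rt
Reagents that add atoms: pinacolborane, [H]B1OC(C)(C)C(C)(C)O1
Why: Zirconium-catalysed hydroboration adds H and B syn and places boron on the terminal carbon, which is both the less hindered and the more electron-rich carbon of an alkoxyalkyne, so the (E)-alkoxyvinylboronate should form.

Step 4
Reactants: 2 2-(benzyloxy)-1-bromo-4-methoxybenzene; 7 (E)-alkoxyvinylboronate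
Product: 8 2-(benzyloxy)-4-methoxy-1-[(E)-2-{[(1S,2R)-2-phenylcyclohexyl]oxy}ethenyl]benzene
Conditions: Pd(OAc)2 (3 mol %), SPhos, K3PO4, THF/H2O, 60 °C
Reagents that add atoms: none
Why: Suzuki–Miyaura coupling (oxidative addition of the aryl bromide to zerovalent palladium, transmetalation, reductive elimination) retains the alkene geometry, and the basic medium protects the acid-sensitive enol ether.

Step 5
Reactants: 2 2-(benzyloxy)-1-bromo-4-methoxybenzene
Product: 9 1-(benzyloxy)-2-bromo-4-iodo-5-methoxybenzene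
Conditions: NIS, CF3CO2H (cat.), MeCN, 0 °C to rt
Reagents that add atoms: N-iodosuccinimide, O=C1CCC(=O)N1I
Why: Electrophilic aromatic iodination goes to the one position that is para to OBn, ortho to OMe and not flanked by two substituents, which gives a halide pair that can be addressed one after the other.

Step 6
Reactants: 10 4-(benzyloxy)-2-hydroxybenzaldehyde
Product: 11 5-(benzyloxy)-2-formylphenyl tert-butyl carbonate
Conditions: Boc2O, DMAP (cat.), i-Pr2NEt (cat.), CH2Cl2, 0 °C to rt
Reagents that add atoms: di-tert-butyl dicarbonate, CC(C)(C)OC(=O)OC(=O)OC(C)(C)C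
Why: DMAP-catalysed O-acylation places the migrating and leaving group for o-quinone methide release on the oxygen that becomes O1.

Step 7
Reactants: 9 1-(benzyloxy)-2-bromo-4-iodo-5-methoxybenzene; 11 5-(benzyloxy)-2-formylphenyl tert-butyl carbonate; 8 ring B (E)-enol ether
Product: 14 (2R,3S,4R)-7-(benzyloxy)-3-[2-(benzyloxy)-4-methoxyphenyl]-4-[4-(benzyloxy)-5-bromo-2-methoxyphenyl]-2-{[(1S,2R)-2-phenylcyclohexyl]oxy}chromane, via arylmagnesium chloride 12 (not isolated), via aryl o-quinone methide 13 (not isolated)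
Conditions: 9, i-PrMgCl, THF, 0 °C to rt; add to 11, Et2O, −78 °C; then 8 (1.5 equiv), −78 °C to rt; aq NH4Cl
Reagents that add atoms: none
Why: Iodine–magnesium exchange spares the bromide, 1,2-addition of 12 to the aldehyde gives a magnesium alkoxide that takes over the Boc group and loses t-BuOCO2MgCl to give the (E)-o-quinone methide 13, and its inverse-electron-demand oxa-Diels–Alder reaction with 8 through the endo approach (alkoxy under the diene) on the alkene face left open by the phenyl group of the auxiliary should set 2R, 3S and 4R at once (2,3-trans from the E alkene, 2,4-cis from endo, hence 3,4-trans).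

Step 8
Reactants: 14 ring C acetal bromide; 7 (E)-alkoxyvinylboronate
Product: 15 (2R,3S,4R)-7-(benzyloxy)-3-[2-(benzyloxy)-4-methoxyphenyl]-4-{4-(benzyloxy)-2-methoxy-5-[(E)-2-{[(1S,2R)-2-phenylcyclohexyl]oxy}ethenyl]phenyl}-2-{[(1S,2R)-2-phenylcyclohexyl]oxy}chromane
Conditions: Pd(OAc)2 (5 mol %), SPhos, K3PO4, THF/H2O, 60 °C
Reagents that add atoms: none
Why: Suzuki–Miyaura coupling with retention of the E geometry meets no base-sensitive group, since all phenols are benzyl ethers and the acetal is stable to base.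

Step 9
Reactants: 11 5-(benzyloxy)-2-formylphenyl tert-butyl carbonate
Product: 16 5-(benzyloxy)-2-(hydroxymethyl)phenyl tert-butyl carbonate
Conditions: BH3·THF, THF, 0 °C; pH 7 buffer
Reagents that add atoms: none
Why: Borane reduction of the aldehyde passes through a borate and not a basic alkoxide, so the carbonate neither migrates nor leaves before it is wanted.

Step 10
Reactants: 15 ring E (E)-enol ether; 16 5-(benzyloxy)-2-(hydroxymethyl)phenyl tert-butyl carbonate
Product: 18 bis-acetal in which the enol ether of 15 has become a (2R,3S)-7-(benzyloxy)-2-{[(1S,2R)-2-phenylcyclohexyl]oxy}chroman-3-yl group on ring E, via o-quinone methide 17 (not isolated)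
Conditions: 16 (3 equiv in portions), t-BuMgCl (1.05 equiv per portion), Et2O/toluene, −78 °C to rt for each portion; aq NH4Cl
Reagents that add atoms: none
Why: t-BuMgCl turns 16 into its magnesium alkoxide, the Boc group moves from the phenolic to the benzylic oxygen and the phenoxide expels t-BuOCO2MgCl, which releases o-quinone methide 17 (O1=C8a–C4a=C4 of rings D and F) at low temperature for an inverse-electron-demand oxa-Diels–Alder reaction with the enol ether of 15; the closest known reaction types are cycloadditions of magnesium-generated o-quinone methides to enol ethers of chiral alcohols and of o-quinone methides to β-alkoxystyrenes. Ring F closes as an intermolecular [4+2] annulation in which C3–C4 runs ahead of O1–C2, and in the stepwise limit the phenoxide closes on the oxocarbenium carbon in a 6-exo-trig mode. C3 is controlled by the auxiliary: in the s-trans enol ether the phenyl group of the (1S,2R)-2-phenylcyclohexyl residue covers one face, so C4 should add to the open face of the aryl-bearing carbon and give 3S, while the E geometry relays this to a 2,3-trans acetal (2R) whose C2 centre is deleted later, so any leakage at C2 is harmless. The regiochemistry requires that the nucleophilic alkene carbon be the one bearing ring E, which the alkoxy donor secures against the opposite (flavan) polarity of a plain styrene. The chemoselectivity requires that 17 meet the enol ether before it oligomerises, which is served by the 7-benzyloxy donor that tempers 17, by portionwise release from an excess of cheap 16, and by the absence of any free OH, acidic site or second nucleophilic π bond in 15. The resident stereocentres of ring C are remote from the alkene and should not interfere.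

Step 11
Reactants: 18 bis-acetal
Product: 19 (3S,4R)-7-(benzyloxy)-3-[2-(benzyloxy)-4-methoxyphenyl]-4-{4-(benzyloxy)-5-[(3S)-7-(benzyloxy)chroman-3-yl]-2-methoxyphenyl}chromane
Conditions: Et3SiH (excess), TMSOTf (cat.), CH2Cl2, −78 to −40 °C; Et3N quench
Reagents that add atoms: none
Why: In this silyl-triflate-catalysed ionic hydrogenation of acetals the more basic exocyclic oxygen is silylated and leaves as the silyl ether of the auxiliary, and each cyclic aryloxocarbenium ion should be trapped by the large excess of silane faster than it can lose its C3 proton in a medium without base, so both C2 carbons become CH2 and C3 and C4 stay untouched.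

Step 12
Reactants: 19 tetra-O-benzyl ether of the target
Product: 20 (3S,4R)-4-{4-hydroxy-5-[(3S)-7-hydroxychroman-3-yl]-2-methoxyphenyl}-3-(2-hydroxy-4-methoxyphenyl)chroman-7-ol
Conditions: H2 (1 atm), Pd/C, EtOAc/MeOH, rt
Reagents that add atoms: none
Why: Hydrogenolysis cleaves the four aryl benzyl ethers, while the chroman O1–C2 bonds are not benzylic and the diarylmethine C–C bonds and methyl ethers are inert.

Compound list
1 | 2-bromo-5-methoxyphenol | COc1ccc(Br)c(O)c1 | starting material
2 | 2-(benzyloxy)-1-bromo-4-methoxybenzene | COc1ccc(Br)c(OCc2ccccc2)c1 | intermediate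
3 | (1S,2R)-trans-2-phenylcyclohexanol | O[C@H]1CCCC[C@@H]1c1ccccc1 | starting material
4 | (1S,2R)-1-{[(E)-1,2-dichloroethenyl]oxy}-2-phenylcyclohexane | Cl/C=C(/Cl)O[C@H]1CCCC[C@@H]1c1ccccc1 | intermediate
5 | lithium 2-{[(1S,2R)-2-phenylcyclohexyl]oxy}acetylide | [Li]C#CO[C@H]1CCCC[C@@H]1c1ccccc1 | intermediate
6 | (1S,2R)-1-(ethynyloxy)-2-phenylcyclohexane | C#CO[C@H]1CCCC[C@@H]1c1ccccc1 | intermediate
7 | 2-[(E)-2-{[(1S,2R)-2-phenylcyclohexyl]oxy}ethenyl]-4,4,5,5-tetramethyl-1,3,2-dioxaborolane | CC1(C)OB(/C=C/O[C@H]2CCCC[C@@H]2c2ccccc2)OC1(C)C | intermediate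
8 | 2-(benzyloxy)-4-methoxy-1-[(E)-2-{[(1S,2R)-2-phenylcyclohexyl]oxy}ethenyl]benzene | COc1ccc(/C=C/O[C@H]2CCCC[C@@H]2c2ccccc2)c(OCc2ccccc2)c1 | intermediate
9 | 1-(benzyloxy)-2-bromo-4-iodo-5-methoxybenzene | COc1cc(OCc2ccccc2)c(Br)cc1I | intermediate
10 | 4-(benzyloxy)-2-hydroxybenzaldehyde | O=Cc1ccc(OCc2ccccc2)cc1O | starting material
11 | 5-(benzyloxy)-2-formylphenyl tert-butyl carbonate | CC(C)(C)OC(=O)Oc1cc(OCc2ccccc2)ccc1C=O | intermediate
12 | [4-(benzyloxy)-5-bromo-2-methoxyphenyl]magnesium chloride | COc1cc(OCc2ccccc2)c(Br)cc1[Mg]Cl | intermediate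
13 | (6E)-3-(benzyloxy)-6-[4-(benzyloxy)-5-bromo-2-methoxybenzylidene]cyclohexa-2,4-dien-1-one | COc1cc(OCc2ccccc2)c(Br)cc1/C=C1\C=CC(OCc2ccccc2)=CC1=O | intermediate
14 | (2R,3S,4R)-7-(benzyloxy)-3-[2-(benzyloxy)-4-methoxyphenyl]-4-[4-(benzyloxy)-5-bromo-2-methoxyphenyl]-2-{[(1S,2R)-2-phenylcyclohexyl]oxy}chromane | COc1ccc([C@H]2[C@H](O[C@H]3CCCC[C@@H]3c3ccccc3)Oc3cc(OCc4ccccc4)ccc3[C@@H]2c2cc(Br)c(OCc3ccccc3)cc2OC)c(OCc2ccccc2)c1 | intermediate
15 | 14 with the bromine replaced by an (E)-2-{[(1S,2R)-2-phenylcyclohexyl]oxy}ethenyl group | COc1ccc([C@H]2[C@H](O[C@H]3CCCC[C@@H]3c3ccccc3)Oc3cc(OCc4ccccc4)ccc3[C@@H]2c2cc(/C=C/O[C@H]3CCCC[C@@H]3c3ccccc3)c(OCc3ccccc3)cc2OC)c(OCc2ccccc2)c1 | intermediate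
16 | 5-(benzyloxy)-2-(hydroxymethyl)phenyl tert-butyl carbonate | CC(C)(C)OC(=O)Oc1cc(OCc2ccccc2)ccc1CO | intermediate
17 | 3-(benzyloxy)-6-methylidenecyclohexa-2,4-dien-1-one | C=C1C=CC(OCc2ccccc2)=CC1=O | intermediate
18 | bis-acetal: upper chromane (2R,3S,4R) as in 14, ring E carrying a (2R,3S)-7-(benzyloxy)-2-{[(1S,2R)-2-phenylcyclohexyl]oxy}chroman-3-yl group | COc1ccc([C@H]2[C@H](O[C@H]3CCCC[C@@H]3c3ccccc3)Oc3cc(OCc4ccccc4)ccc3[C@@H]2c2cc([C@H]3[C@H](O[C@H]4CCCC[C@@H]4c4ccccc4)Oc4cc(OCc5ccccc5)ccc4C3)c(OCc3ccccc3)cc2OC)c(OCc2ccccc2)c1 | intermediate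
19 | (3S,4R)-7-(benzyloxy)-3-[2-(benzyloxy)-4-methoxyphenyl]-4-{4-(benzyloxy)-5-[(3S)-7-(benzyloxy)chroman-3-yl]-2-methoxyphenyl}chromane | COc1ccc([C@H]2COc3cc(OCc4ccccc4)ccc3[C@@H]2c2cc([C@H]3COc4cc(OCc5ccccc5)ccc4C3)c(OCc3ccccc3)cc2OC)c(OCc2ccccc2)c1 | intermediate
20 | (3S,4R)-4-{4-hydroxy-5-[(3S)-7-hydroxychroman-3-yl]-2-methoxyphenyl}-3-(2-hydroxy-4-methoxyphenyl)chroman-7-ol (CNP0152030.1) | COc1ccc([C@H]2COc3cc(O)ccc3[C@@H]2c2cc([C@H]3COc4cc(O)ccc4C3)c(O)cc2OC)c(O)c1 | target

Total step count: 12. Longest linear sequence: 8 steps (steps 2, 3, 4, 7, 8, 10, 11, 12, from 3 to 20).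

Steps most likely to fail

Step 10. Self-condensation of the o-quinone methide may outrun its capture by the hindered β-aryl enol ether, which is the limiting partner here, or the auxiliary may discriminate the two alkene faces poorly. The fallback replaces the cycloaddition by enolate alkylation and etherification. It sets out from 15 and 16 and comes back at 19.
- Mild hydrolysis of the enol ether of 15 (PPTS, wet acetone, rt) would give arylacetaldehyde F1. The mixed aryl alkyl acetal of ring C hydrolyses far more slowly.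
- Pinnick oxidation (NaClO2, NaH2PO4, 2-methyl-2-butene) would give arylacetic acid F2.
- Acylation of lithiated (S)-4-benzyl-2-oxazolidinone through the pivaloyl mixed anhydride would give N-acyloxazolidinone F3.
- Appel bromination of 16 (CBr4, PPh3, CH2Cl2, 0 °C) would give benzyl bromide F4.
- Evans alkylation of the sodium (Z)-enolate of F3 (NaHMDS, THF, −78 °C) with F4, on the face away from the benzyl group of the oxazolidinone, would set the S centre in alkylated imide F5.
- LiBH4 (THF/MeOH) would remove the oxazolidinone and the carbonate together to give phenol alcohol F6.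
- Mitsunobu etherification (PPh3, DIAD, THF) would close ring F without touching C3 to give mono-acetal chroman F7, which loses its remaining acetal under the conditions of step 11 and gives 19.

Step 7. The aryl o-quinone methide carries two donor groups and may react sluggishly. Poor endo/exo or facial selectivity would also leave the 3,4-trans relation unsecured. The fallback makes the C4–aryl bond after ring C instead of before it. It sets out from 8, 16 and 2 and comes back at 14.
- Enol ether 8, which can be used in excess here, and the parent o-quinone methide 17 released from 16 (t-BuMgCl, Et2O, −78 °C to rt) would give 4-unsubstituted acetal F8.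
- DDQ in CH2Cl2/MeOH would abstract hydride from C4 and give 4-methoxy ether F9. C4 is the benzylic position para to the 7-benzyloxy group, whereas C3 is deactivated by the neighbouring acetal carbon.
- BF3·OEt2 (CH2Cl2, −78 °C) would ionise the C4–OMe bond, whose cation is carried by both ring A oxygens. Friedel–Crafts attack of arene 2 through its position para to OBn, anti to the 3-aryl group, would give 14.

Step 11. Loss of the C3 proton from the oxocarbenium ion would scramble the lower C3 centre, and endocyclic C–O cleavage would open a pyran ring. The fallback changes the oxidation level and recloses the rings. It sets out from 18 and comes back at 19.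
- Direct oxidation of both cyclic acetals (m-CPBA, BF3·OEt2, CH2Cl2, 0 °C), in which the peracid intercepts the cation, would give bis(dihydrocoumarin) F10.
- LiAlH4 (THF, −20 °C) would give bis(phenol) diol F11.
- Double Mitsunobu etherification (PPh3, DIAD, THF), which engages only the primary alcohols and the two free ring A and ring D phenols, would give 19.

Further compounds
F1 | step 10 | 14 with the bromine replaced by a 2-oxoethyl group (arylacetaldehyde) | COc1ccc([C@H]2[C@H](O[C@H]3CCCC[C@@H]3c3ccccc3)Oc3cc(OCc4ccccc4)ccc3[C@@H]2c2cc(CC=O)c(OCc3ccccc3)cc2OC)c(OCc2ccccc2)c1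
F2 | step 10 | 14 with the bromine replaced by a carboxymethyl group (arylacetic acid) | COc1ccc([C@H]2[C@H](O[C@H]3CCCC[C@@H]3c3ccccc3)Oc3cc(OCc4ccccc4)ccc3[C@@H]2c2cc(CC(=O)O)c(OCc3ccccc3)cc2OC)c(OCc2ccccc2)c1
F3 | step 10 | (4S)-4-benzyl-2-oxazolidinone imide of F2 | COc1ccc([C@H]2[C@H](O[C@H]3CCCC[C@@H]3c3ccccc3)Oc3cc(OCc4ccccc4)ccc3[C@@H]2c2cc(CC(=O)N3[C@@H](Cc4ccccc4)COC3=O)c(OCc3ccccc3)cc2OC)c(OCc2ccccc2)c1
F4 | step 10 | 5-(benzyloxy)-2-(bromomethyl)phenyl tert-butyl carbonate | CC(C)(C)OC(=O)Oc1cc(OCc2ccccc2)ccc1CBr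
F5 | step 10 | F3 alkylated at the α-carbon (S) with the 4-(benzyloxy)-2-[(tert-butoxycarbonyl)oxy]benzyl group | COc1ccc([C@H]2[C@H](O[C@H]3CCCC[C@@H]3c3ccccc3)Oc3cc(OCc4ccccc4)ccc3[C@@H]2c2cc([C@H](Cc3ccc(OCc4ccccc4)cc3OC(=O)OC(C)(C)C)C(=O)N3[C@@H](Cc4ccccc4)COC3=O)c(OCc3ccccc3)cc2OC)c(OCc2ccccc2)c1
F6 | step 10 | 14 with the bromine replaced by an (S)-1-[4-(benzyloxy)-2-hydroxyphenyl]-3-hydroxypropan-2-yl group | COc1ccc([C@H]2[C@H](O[C@H]3CCCC[C@@H]3c3ccccc3)Oc3cc(OCc4ccccc4)ccc3[C@@H]2c2cc([C@H](Cc3ccc(OCc4ccccc4)cc3O)CO)c(OCc3ccccc3)cc2OC)c(OCc2ccccc2)c1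
F7 | step 10 | 14 with the bromine replaced by a (3S)-7-(benzyloxy)chroman-3-yl group (mono-acetal of 19) | COc1ccc([C@H]2[C@H](O[C@H]3CCCC[C@@H]3c3ccccc3)Oc3cc(OCc4ccccc4)ccc3[C@@H]2c2cc([C@H]3COc4cc(OCc5ccccc5)ccc4C3)c(OCc3ccccc3)cc2OC)c(OCc2ccccc2)c1
F8 | step 7 | (2R,3S)-7-(benzyloxy)-3-[2-(benzyloxy)-4-methoxyphenyl]-2-{[(1S,2R)-2-phenylcyclohexyl]oxy}chromane | COc1ccc([C@H]2[C@H](O[C@H]3CCCC[C@@H]3c3ccccc3)Oc3cc(OCc4ccccc4)ccc3C2)c(OCc2ccccc2)c1
F9 | step 7 | (2R,3R,4R)-7-(benzyloxy)-3-[2-(benzyloxy)-4-methoxyphenyl]-4-methoxy-2-{[(1S,2R)-2-phenylcyclohexyl]oxy}chromane (4-OMe trans to the 3-aryl group) | COc1ccc([C@H]2[C@H](O[C@H]3CCCC[C@@H]3c3ccccc3)Oc3cc(OCc4ccccc4)ccc3[C@@H]2OC)c(OCc2ccccc2)c1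
F10 | step 11 | bis(dihydrocoumarin): 19 with both C2 methylene groups replaced by lactone carbonyl groups, (3S,4R) and (3S) | COc1ccc([C@H]2C(=O)Oc3cc(OCc4ccccc4)ccc3[C@@H]2c2cc([C@H]3C(=O)Oc4cc(OCc5ccccc5)ccc4C3)c(OCc3ccccc3)cc2OC)c(OCc2ccccc2)c1
F11 | step 11 | bis(phenol) diol: 19 with both O1–C2 bonds opened to a ring A or ring D phenol and a CH2OH group, all three stereocentres as in 19 | COc1ccc([C@@H](CO)[C@H](c2ccc(OCc3ccccc3)cc2O)c2cc([C@@H](CO)Cc3ccc(OCc4ccccc4)cc3O)c(OCc3ccccc3)cc2OC)c(OCc2ccccc2)c1
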